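Late in the autumn run the Qd reading had fallen from 14.0 % to 7.9 %, while Qf read 7.0 %, so I took no ratio from late readings. This note is for whoever takes over north-east, where c(Qb) is charged at the start and Qa is fed over 20 min.

| setting | noon | dusk | autumn | north-east | south-west | south-east | south |
|---|---|---|---|---|---|---|---|
| Qa | 0.50 M | 0.50 M | 0.50 M | 0.50 M (fed, over 20 min) | 0.50 M | 0.50 M | 0.50 M |
| Qb | 0.475 M | 0.24 M | 0.95 M | 0.475 M | 0.475 M | 0.475 M (fed, over 20 min) | 0.475 M (fed, over 5.0 min) |
| remark | run made earlier | run made earlier | run made earlier | all else is in the flask from the start; the feed brings no volume worth counting | everything together at the start | all else is in the flask from the start; the feed brings no volume worth counting | all else is in the flask from the start; the feed brings no volume worth counting |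
| time |  |  |  | 25 min | 25 min | 25 min | 25 min |

| run | time / min | Qd / % | Qf / % |
|---|---|---|---|
| noon | 1.33 | 6.0 | 0.5 |
| noon | 4.00 | 9.5 | 2.0 |
| noon | 8.00 | 9.9 | 1.3 |
| noon | 10.0 | 8.9 | 1.9 |
| noon | 15.0 | 8.0 | 1.8 |
| dusk | 1.33 | 3.3 | 1.2 |
| dusk | 2.50 | 4.9 | 0 |
| dusk | 4.00 | 6.6 | 0 |
| dusk | 8.00 | 6.0 | 0.9 |
| dusk | 15.0 | 5.4 | 1.6 |
| autumn | 3.00 | 13.5 | 3.7 |
| autumn | 6.00 | 14.0 | 6.1 |
| autumn | 10.0 | 11.1 | 6.9 |
| autumn | 12.0 | 10.1 | 6.6 |
| autumn | 15.0 | 7.9 | 7.0 |

(readings scatter by 0.5 percentage points)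

- candidate steps: Qd <-> Qh; Qd + Qc -> Qg; Qb + Qe -> Qf + Qc; Qb -> Qj; Qa + Qb -> Qe + Qc; Qa + Qb -> Qd + Qc; Qb + Qd -> Qf + Qc

- the flask that comes out highest in share of Qd in Qd plus Qf, or "all alike" when all lie within 1.5 percentage points (north-east / south-west / south-east / south / all alike)
- share of Qd in Qd plus Qf at the end, north-east
- share of Qd in Qd plus Qf at the end, south-west
- share of Qd in Qd plus Qf at the end, south-east
- share of Qd in Qd plus Qf at the end, south

I assumed that Qf forms as Qb meets the mono adducts, so that Qf per Qd rises with the Qb charge until Qd fades. I therefore carried the overrun, meaning Qf over Qd per molar of Qb charged, read before the fade: 0.288 M⁻¹, from the autumn reading at 3.00 min. Its Qf stands well clear of the scatter of 0.5 percentage points. With 0.475 M of Qb, I expected a share of 87.9 % in north-east when you came, and I asked you to leave that charge alone, since on this rule more Qb means more Qf per Qd.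

The forecast named north-east with 92 %, above my figure, and gave 76 %, 83 % and 78 % for south-west, south-east and south. Of the Qa feed it wrote “Feeding Qa starves the reaction”.

    Qd ⇌ Qh (K = 1.20, k = 2.50 min⁻¹)
    Qd + Qc → Qg (k = 0.550 M⁻¹ min⁻¹)
    Qb + Qe → Qf + Qc (k = 0.100 M⁻¹ min⁻¹)
    Qb → Qj (k = 0.250 min⁻¹)
    Qa + Qb → Qe + Qc (k = 0.0870 M⁻¹ min⁻¹)
    Qa + Qb → Qd + Qc (k = 0.290 M⁻¹ min⁻¹)
    Qb + Qd → Qf + Qc (k = 0.200 M⁻¹ min⁻¹)

The flasks gave 86.8 %, 73.0 %, 82.0 % and 75.3 % in that order, so north-east came out highest. North-east ended with an overrun of 0.320 M⁻¹. A neighbour of it with 0.19 M of Qb, where 0.288 M⁻¹ gives 94.8 %, reached 94.9 %. In north-east, Qd and Qh relaxed by their own step, both ways together, with a half-life of 0.151 min, far shorter than the 25 min run, and at the end the forward rate of Qd to Qh, with the way back not counted, stood at 110 times the rate of Qd to Qg. Qh over Qd there stood at 1.21, against an equilibrium constant of 1.2.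

The data were computed from invented constants; the scatter is artificial.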